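**Assumptions (one line):** The catalyst and proline antipodes are chosen to give (R)-3 and (S)-7. Diastereomer ratios at steps 5, 6 and 8 are assumed to be at least about 4:1, with the minor isomer removed by chromatography.

## Retrosynthetic overview
1. Acetylcaespitol comes from acetylation of alcohol 18. The tetrahydropyran is formed last by 6-endo anti-bromoetherification of tertiary alcohol 16 onto a prenyl alkene.
2. The prenyl alkene comes from cross-metathesis of allyl compound 14, done after the ring dihalide is in place. The cyclohexane Br/Cl pair comes from hydroxyl-directed anti-bromochlorination of the 1-methylcyclohexene in 11, with Br delivered syn to C7–O.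
3. Tertiary carbinol 11 comes from Felkin addition of MeLi to α-silyloxy ketone 9. That ketone comes from proline aminoxylation of ketone 5, which comes from allylation of 3.
4. Ketone 3 comes from an amine-catalysed Diels–Alder reaction of isoprene and methyl vinyl ketone, which sets C4. Ring order: cyclohexene, then cyclohexane dihalide, then tetrahydropyran.

## Route

**Step 1**
Reactants: 1 isoprene; 2 methyl vinyl ketone
Product: 3 (R)-1-(4-methylcyclohex-3-en-1-yl)ethan-1-one
Conditions: chiral imidazolidinone·TfOH (20 mol%), MeCN/H2O, –20 °C, 48 h, excess isoprene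
Reagents that add atoms: none (both reactants are incorporated)
Why: Amine-catalysed iminium-type Diels–Alder reaction that gives the "para" adduct, with the catalyst shielding one enone face to set C4 (R).

**Step 2**
Reactants: 3; 4 allyl bromide
Product: 5 (R)-1-(4-methylcyclohex-3-en-1-yl)pent-4-en-1-one
Conditions: LDA (1.05 equiv), THF, –78 °C; then 4, DMPU, –78 → –40 °C
Reagents that add atoms: allyl bromide, C=CCBr
Why: Kinetic deprotonation occurs at the unhindered CH3 and is followed by SN2 alkylation; the low temperature and kinetic conditions protect the C4 stereocentre from epimerisation.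

**Step 3**
Reactants: 5; 6 nitrosobenzene
Product: 7 (S)-2-hydroxy-1-[(R)-4-methylcyclohex-3-en-1-yl]pent-4-en-1-one
Conditions: PhNO (1.5 equiv), proline (30 mol%), DMSO, rt, 3 h; then CuSO4·5H2O (20 mol%), MeOH, rt
Reagents that add atoms: nitrosobenzene, O=Nc1ccccc1 (its O ends up as the C8 hydroxyl)
Why: Enamine-catalysed α-aminoxylation (Hayashi/Zhong type) occurs at the CH2 only, because C4 is tertiary. Proline's acid directs the C–O bond to one enamine face, which sets C8 (S) under catalyst control. Cu(II) then cleaves the N–O bond.

**Step 4**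
Reactants: 7; 8 TBSCl
Product: 9 (S)-2-(TBSO)-1-[(R)-4-methylcyclohex-3-en-1-yl]pent-4-en-1-one
Conditions: TBSCl, imidazole, DMF, rt
Reagents that add atoms: TBSCl, CC(C)(C)[Si](C)(C)Cl
Why: Silylation gives a bulky non-chelating α-oxygen substituent so that the next addition follows the Felkin–Anh model.

**Step 5**
Reactants: 9; 10 MeLi
Product: 11 (2S,3S)-3-(TBSO)-2-[(R)-4-methylcyclohex-3-en-1-yl]hex-5-en-2-ol
Conditions: MeLi (2 equiv), Et2O, –78 °C, 1 h
Reagents that add atoms: MeLi, C[Li]
Why: In the polar Felkin–Anh addition, Me attacks anti to the C8–OTBS bond and past H, giving the tertiary carbinol with C7 (S) and the required C7/C8 relationship.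

**Step 6**
Reactants: 11; 12 NBS; 13 triethylammonium chloride
Product: 14 (2S,3S)-3-(TBSO)-2-[(1R,3R,4R)-3-bromo-4-chloro-4-methylcyclohexyl]hex-5-en-2-ol
Conditions: NaHMDS (1.0 equiv), THF, –78 °C; NBS (1.0 equiv), –78 °C, dark; then Et3N·HCl (3 equiv), CH2Cl2, –78 → –30 °C
Reagents that add atoms: NBS, O=C1CCC(=O)N1Br (Br); Et3N·HCl, CC[NH+](CC)CC.[Cl-] (Cl)
Why: Proposed new method: the tertiary alkoxide and NBS give the alkyl hypobromite, and protonation by Et3NH+ makes it an O-bound Br+ donor. With C7 pseudo-axial on C4, the donor sits 1,3-diaxial to C2, so Br+ is transferred through a six-membered, bicyclo[3.3.1]-like TS to the proximal face of the trisubstituted ring alkene. Chloride then opens the bromonium anti at tertiary C1 from the opposite face, giving Br on C2 syn to C7 and Cl on C1 anti, i.e. (1R,2R) with C4 (R). This is not the face that undirected halogenation favours, where C7 would be equatorial. The closest known chemistry is hypohalite-directed halogenation and NBS/chloride anti-bromochlorination, extended here to ionic Br+ delivery to a remote unactivated cyclohexene. The terminal alkene is about 10^4 times less nucleophilic and is left untouched.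

**Step 7**
Reactants: 14; 15 2-methylbut-2-ene
Product: 16 (2S,3S)-3-(TBSO)-2-[(1R,3R,4R)-3-bromo-4-chloro-4-methylcyclohexyl]-6-methylhept-5-en-2-ol
Conditions: Grubbs II (5 mol%), 2-methylbut-2-ene (20 equiv), CH2Cl2, 40 °C, 12 h
Reagents that add atoms: 2-methylbut-2-ene, CC=C(C)C (gives the =CMe2 terminus; propene is released)
Why: Cross-metathesis converts the monosubstituted alkene into the prenyl alkene, and no competing ring alkene remains after step 6.

**Step 8**
Reactants: 16; 12 NBS
Product: 17 tert-butyl{[(2S,3S,5S)-5-bromo-2-[(1R,3R,4R)-3-bromo-4-chloro-4-methylcyclohexyl]-2,6,6-trimethyloxan-3-yl]oxy}dimethylsilane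
Conditions: NBS (1.1 equiv), NaHCO3, CH2Cl2, –20 °C, 1 h
Reagents that add atoms: NBS, O=C1CCC(=O)N1Br (Br)
Why: Bromoetherification 6-endo at the Markovnikov carbon proceeds by anti addition through a chair-like TS with Br equatorial. The tertiary C7–O bond is retained, and C10 is set (S) by the existing C7 and C8 centres.

**Step 9**
Reactants: 17
Product: 18 (2S,3S,5S)-5-bromo-2-[(1R,3R,4R)-3-bromo-4-chloro-4-methylcyclohexyl]-2,6,6-trimethyloxan-3-ol
Conditions: HF·pyridine, THF/pyridine, 0 °C → rt, 12 h
Reagents that add atoms: none
Why: Fluoride removes the hindered TBS ether. The halides and the tertiary ether survive the buffered HF, and no stereocentre is touched.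

**Step 10**
Reactants: 18; 19 acetic anhydride
Product: 20 acetylcaespitol, (2S,3S,5S)-5-bromo-2-[(1R,3R,4R)-3-bromo-4-chloro-4-methylcyclohexyl]-2,6,6-trimethyloxan-3-yl acetate
Conditions: Ac2O, DMAP, pyridine, rt
Reagents that add atoms: acetic anhydride, CC(=O)OC(C)=O
Why: Ordinary O-acylation of the secondary alcohol with retention at C8.

## Compound list
1 | isoprene | C=CC(C)=C | starting material
2 | methyl vinyl ketone | C=CC(C)=O | starting material
3 | (R)-1-(4-methylcyclohex-3-en-1-yl)ethan-1-one | CC(=O)[C@@H]1CCC(C)=CC1 | intermediate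
4 | allyl bromide | C=CCBr | starting material
5 | (R)-1-(4-methylcyclohex-3-en-1-yl)pent-4-en-1-one | C=CCCC(=O)[C@@H]1CCC(C)=CC1 | intermediate
6 | nitrosobenzene | O=Nc1ccccc1 | starting material
7 | (S)-2-hydroxy-1-[(R)-4-methylcyclohex-3-en-1-yl]pent-4-en-1-one | C=CC[C@H](O)C(=O)[C@@H]1CCC(C)=CC1 | intermediate
8 | tert-butyldimethylsilyl chloride | CC(C)(C)[Si](C)(C)Cl | starting material
9 | TBS ether of 7 | C=CC[C@H](O[Si](C)(C)C(C)(C)C)C(=O)[C@@H]1CCC(C)=CC1 | intermediate
10 | methyllithium | C[Li] | starting material
11 | (2S,3S)-3-(TBSO)-2-[(R)-4-methylcyclohex-3-en-1-yl]hex-5-en-2-ol | C=CC[C@H](O[Si](C)(C)C(C)(C)C)[C@@](C)(O)[C@@H]1CCC(C)=CC1 | intermediate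
12 | N-bromosuccinimide | O=C1CCC(=O)N1Br | starting material
13 | triethylammonium chloride | CC[NH+](CC)CC.[Cl-] | starting material
14 | dihalide from step 6 | C=CC[C@H](O[Si](C)(C)C(C)(C)C)[C@@](C)(O)[C@@H]1CC[C@@](C)(Cl)[C@H](Br)C1 | intermediate
15 | 2-methylbut-2-ene | CC=C(C)C | starting material
16 | prenyl compound from step 7 | CC(C)=CC[C@H](O[Si](C)(C)C(C)(C)C)[C@@](C)(O)[C@@H]1CC[C@@](C)(Cl)[C@H](Br)C1 | intermediate
17 | TBS-protected tetrahydropyran | CC(C)(C)[Si](C)(C)O[C@H]1C[C@H](Br)C(C)(C)O[C@@]1(C)[C@@H]1CC[C@@](C)(Cl)[C@H](Br)C1 | intermediate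
18 | free alcohol (oxan-3-ol) | O[C@H]1C[C@H](Br)C(C)(C)O[C@@]1(C)[C@@H]1CC[C@@](C)(Cl)[C@H](Br)C1 | intermediate
19 | acetic anhydride | CC(=O)OC(C)=O | starting material
20 | acetylcaespitol | CC(=O)O[C@H]1C[C@H](Br)C(C)(C)O[C@@]1(C)[C@@H]1CC[C@@](C)(Cl)[C@H](Br)C1 | target

## Totals
Total steps: 10. Longest linear sequence: 10 steps (isoprene and methyl vinyl ketone to acetylcaespitol). Steps 9 and 10 can be telescoped.

## Three steps most likely to fail
1. **Step 6 (the proposed new step).** Free NBS could brominate the ring alkene on the face anti to C7. That would give the C1/C2 epimer or a bromo-cineole (2-oxabicyclo[2.2.2]octane). The hypobromite could also decompose by β-scission.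
   - Fallback (known chemistry): run undirected NBS/Et4NCl anti-bromochlorination on 11 or on an analogue, and isolate the target diastereomer by preparative HPLC.
2. **Step 5 (Felkin diastereoselectivity at C7).** The Me addition may give a poor dr.
   - Fallback: use the opposite proline enantiomer and add MeMgBr to free hydroxy ketone 7 under chelation control, giving the unlike (7S,8R) diol. Then oxidise C8–OH selectively (TEMPO/PhI(OAc)2) and reduce the resulting α-ketol with a non-chelating bulky hydride to reach the (7S,8S) diol.
3. **Step 1 (organocatalytic Diels–Alder of isoprene with methyl vinyl ketone).** Reactivity and ee may be too low.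
   - Fallback: take (R)-(+)-limonene, selectively dihydroxylate the terminal alkene (NBS/H2O, then base and hydrolysis), and cleave with NaIO4. This gives (R)-3, which then follows the same route.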